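## Retrosynthetic overview

1. Laucapyranoid A 17 ⇐ δ-lactone 15: C6 is carried at the carboxyl level and returned to the enol ether level at the end (Petasis methylenation, then acid-induced migration of the exocyclic double bond into the ring).
2. 15 ⇐ ester 9 + epoxy triflate 12 + bromide in one flask: C5–C4 by enolate alkylation, C3–Br by epoxide opening, and last the oxane ring by O1–C6 lactonization.
3. Enabling feature: in the oxane ring O1 sits on the gem-dimethyl carbon C2 next to the bromine-bearing C3 (a trans O/Br pair, the mark of an epoxide opened by bromide), and C6 is bonded to C5, the carbon that carries the cyclohexyl ring. With C6 as an ester carbonyl, C5 is an enolate carbon and O1–C6 an acyl–oxygen bond.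
4. 9 ⇐ alkylidene ester 8 ⇐ bromohydrin 7 ⇐ epoxide 6 ⇐ dienoate 5 ⇐ 4-methylanisole: Br and Cl are installed while C1 of the carbocycle is sp2, and C1–H is set last, anti to the axial Br. This gives the all-equatorial Br/Cl/side-chain pattern, which direct bromochlorination of a 4-substituted 1-methylcyclohexene is not expected to give (trans-diaxial opening would place Br trans to the side chain).
5. Ring order: the carbocycle is the arene ring of the starting material (Birch reduction); the oxane ring is formed in step 9; 12 comes from prenol by Sharpless epoxidation.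

Key step: step 9

Remark on the chemistry: 5–8 are E/Z mixtures about the exocyclic C=C bond and 13–16 are epimer mixtures at the carbon α to the carbonyl group (C5 of the later pyran); both disappear in steps 6 and 10 and are left undefined in the SMILES; the descriptor at ring carbon 1 is R in 9 and S from 13 on only because the CIP priorities of its substituents change.

## Route

Step 1
Reactants: 1 4-methylanisole
Product: 3 4-methylcyclohex-3-en-1-one, via enol ether diene 2 (not isolated)
Conditions: Li, NH3(l), t-BuOH, THF, −78 → −33 °C; then (CO2H)2, H2O–THF, 23 °C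
Reagents that add atoms: water, O
Why: Birch reduction of the anisole gives the 1-methoxy-1,4-diene 2, whose enol ether is hydrolysed by the weak acid to the β,γ-unsaturated ketone without migration of the ring double bond; no stereocentre is formed.

Step 2
Reactants: 3 4-methylcyclohex-3-en-1-one; 4 ethyl (triphenylphosphoranylidene)acetate
Product: 5 ethyl 2-(4-methylcyclohex-3-en-1-ylidene)acetate
Conditions: PhMe, 90 °C
Reagents that add atoms: none
Why: Wittig olefination with a stabilized, non-basic ylide converts the ketone into the exocyclic enoate without conjugating the β,γ-double bond; the E/Z mixture is used as such because ring carbon 1 becomes sp3 in step 6.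

Step 3
Reactants: 5 ethyl 2-(4-methylcyclohex-3-en-1-ylidene)acetate
Product: 6 ethyl 2-[(1S,6R)-1-methyl-7-oxabicyclo[4.1.0]heptan-4-ylidene]acetate
Conditions: 1,2:4,5-di-O-isopropylidene-β-D-erythro-2,3-hexodiulo-2,6-pyranose (30 mol %), KHSO5 (as 2KHSO5·KHSO4·K2SO4), K2CO3, Bu4NHSO4, MeCN–CH2(OMe)2, aq. Na2B4O7 buffer, 0 °C
Reagents that add atoms: potassium peroxymonosulfate, [K+].[O-]S(=O)(=O)OO
Why: Shi asymmetric epoxidation: the chiral dioxirane reacts only with the electron-rich trisubstituted ring alkene (the enoate is inert) through the spiro transition state, in which the D-fructose-derived ketone should deliver oxygen to the face that gives the (1S,6R)-epoxide, so both ring stereocentres are set under catalyst control.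

Step 4
Reactants: 6 ethyl 2-[(1S,6R)-1-methyl-7-oxabicyclo[4.1.0]heptan-4-ylidene]acetate
Product: 7 ethyl 2-[(3S,4S)-3-bromo-4-hydroxy-4-methylcyclohexylidene]acetate
Conditions: Li2NiBr4 (from LiBr and NiBr2), THF, 0 → 23 °C; pH 7 buffer
Reagents that add atoms: dilithium tetrabromonickelate, [Li+].[Li+].Br[Ni-2](Br)(Br)Br
Why: SN2 opening of the trisubstituted epoxide by soft bromide at the less substituted carbon (trans-diaxial opening) inverts that carbon and leaves the tertiary carbinol carbon untouched, which should give the trans bromohydrin with the C–Br stereocentre of the target.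

Step 5
Reactants: 7 ethyl 2-[(3S,4S)-3-bromo-4-hydroxy-4-methylcyclohexylidene]acetate
Product: 8 ethyl 2-[(3S,4S)-3-bromo-4-chloro-4-methylcyclohexylidene]acetate
Conditions: SOCl2, CH2Cl2, 0 → 23 °C
Reagents that add atoms: thionyl chloride, ClS(Cl)=O
Why: Deoxychlorination of the tertiary alcohol with neighbouring-group participation: the chlorosulfite ionizes with help of the anti-periplanar bromine to a bromonium ion, which chloride should open at the tertiary (Markovnikov) carbon, so the C–Cl bond forms with net retention (double inversion) and Br and Cl stay trans; the sp2 ring carbon 1 leaves the ring without a substituent that could bias this opening.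

Step 6
Reactants: 8 ethyl 2-[(3S,4S)-3-bromo-4-chloro-4-methylcyclohexylidene]acetate
Product: 9 ethyl 2-[(1R,3S,4S)-3-bromo-4-chloro-4-methylcyclohexyl]acetate
Conditions: H2 (1 atm), [Ir(cod)(PCy3)(py)]PF6 (5 mol %), CH2Cl2, 23 °C
Reagents that add atoms: none
Why: Ester-assisted homogeneous hydrogenation of the trisubstituted alkene: in the preferred chair of 8 (Br and Cl trans-diaxial, methyl equatorial) the axial bromine shields one face of the exocyclic alkene carbon, so the bulky cationic iridium hydride should add hydrogen from the opposite, equatorial face and place the acetate arm cis to bromine (steric approach control as in additions to 3-axially substituted cyclohexanones), which sets ring carbon 1.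

Step 7
Reactants: 10 3-methylbut-2-en-1-ol
Product: 11 [(2S)-3,3-dimethyloxiran-2-yl]methanol
Conditions: Ti(OiPr)4 (5 mol %), L-(+)-diisopropyl tartrate (6 mol %), t-BuOOH, 4 Å molecular sieves, CH2Cl2, −20 °C
Reagents that add atoms: tert-butyl hydroperoxide, CC(C)(C)OO
Why: Sharpless asymmetric epoxidation of the allylic alcohol; with the L-(+)-tartrate ligand oxygen is delivered to the face that gives the (2S)-epoxy alcohol (the same sense as for geraniol), so the single stereocentre is set by the catalyst.

Step 8
Reactants: 11 [(2S)-3,3-dimethyloxiran-2-yl]methanol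
Product: 12 [(2S)-3,3-dimethyloxiran-2-yl]methyl trifluoromethanesulfonate
Conditions: Tf2O, 2,6-lutidine, CH2Cl2, −78 °C; used at once in step 9
Reagents that add atoms: trifluoromethanesulfonic anhydride, O=S(=O)(OS(=O)(=O)C(F)(F)F)C(F)(F)F
Why: O-sulfonylation of the primary alcohol gives a primary triflate that is a far better leaving group than the neighbouring epoxide; the stereocentre is not touched.

Step 9
Reactants: 9 ethyl 2-[(1R,3S,4S)-3-bromo-4-chloro-4-methylcyclohexyl]acetate; 12 [(2S)-3,3-dimethyloxiran-2-yl]methyl trifluoromethanesulfonate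
Product: 15 (5R)-5-bromo-3-[(1S,3S,4S)-3-bromo-4-chloro-4-methylcyclohexyl]-6,6-dimethyloxan-2-one, via epoxy ester 13 (not isolated), via bromohydrin ester 14 (not isolated)
Conditions: LiN(iPr)2, THF, −78 °C; 12, −78 °C; then Li2NiBr4, THF, −78 → 23 °C; then TsOH·H2O, 40 °C
Reagents that add atoms: dilithium tetrabromonickelate, [Li+].[Li+].Br[Ni-2](Br)(Br)Br
Why: The lithium enolate of 9 displaces the primary triflate of 12 at −78 °C (SN2 alkylation of an ester enolate; the epoxide is not touched) to give 13, and Li2NiBr4 then delivers soft bromide to the less substituted epoxide carbon with inversion, which converts the (S)-epoxide carbon into the (R)-configured C–Br carbon and releases the tertiary alkoxide of 14. This alkoxide attacks the ester carbonyl in a 6-exo-trig acyl substitution (completed by TsOH) and so closes the oxane ring by forming the O1–C6 bond as a δ-lactone. The closest known reaction types are the alkylation of ester enolates with glycidyl triflates, the bromide opening of trisubstituted epoxides at the secondary carbon and the lactonization of δ-hydroxy esters, here run in one flask so that three components (the C5–C6 unit, the C4–C3–C2–O1 unit and bromide) are joined around the heterocycle. The only new stereocentre that survives is the C–Br carbon, controlled by the epoxide configuration from step 7 through SN2 inversion; the carbon α to the carbonyl forms as an epimer mixture that step 10 erases. The step needs alkylation at the triflate carbon instead of the epoxide (secured by the leaving-group difference at −78 °C), bromide attack at the secondary instead of the quaternary epoxide carbon (secured by the soft, weakly Lewis acidic bromide source and by sterics) and ring closure by the tertiary alkoxide instead of by the ester carbonyl oxygen (secured by the absence of a strong Lewis acid and by the gem-dimethyl effect). A minor enantiomer of either fragment ends as a diastereomer of 15 and should be removable at this stage.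

Step 10
Reactants: 15 (5R)-5-bromo-3-[(1S,3S,4S)-3-bromo-4-chloro-4-methylcyclohexyl]-6,6-dimethyloxan-2-one
Product: 17 (3R)-3-bromo-5-[(1S,3S,4S)-3-bromo-4-chloro-4-methylcyclohexyl]-2,2,6-trimethyl-3,4-dihydro-2H-pyran (laucapyranoid A), via exocyclic enol ether 16 (not isolated)
Conditions: Cp2TiMe2, PhMe–THF, 65 °C; then pyridinium p-toluenesulfonate (cat.), 23 °C
Reagents that add atoms: dimethyltitanocene, C[Ti](C)(C1C=CC=C1)C1C=CC=C1
Why: Petasis methylenation converts the lactone carbonyl into the exocyclic enol ether 16, and mild acid then moves the double bond through the oxocarbenium ion into the ring to the more stable tetrasubstituted enol ether, which removes the α-stereocentre and touches no other stereocentre.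

## Compound list

1 | 4-methylanisole | COc1ccc(C)cc1 | starting material
2 | 1-methoxy-4-methylcyclohexa-1,4-diene | COC1=CCC(C)=CC1 | intermediate
3 | 4-methylcyclohex-3-en-1-one | CC1=CCC(=O)CC1 | intermediate
4 | ethyl (triphenylphosphoranylidene)acetate | CCOC(=O)C=P(c1ccccc1)(c1ccccc1)c1ccccc1 | starting material
5 | ethyl 2-(4-methylcyclohex-3-en-1-ylidene)acetate (E/Z mixture) | CCOC(=O)C=C1CCC(C)=CC1 | intermediate
6 | ethyl 2-[(1S,6R)-1-methyl-7-oxabicyclo[4.1.0]heptan-4-ylidene]acetate (E/Z mixture) | CCOC(=O)C=C1CC[C@]2(C)O[C@@H]2C1 | intermediate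
7 | ethyl 2-[(3S,4S)-3-bromo-4-hydroxy-4-methylcyclohexylidene]acetate (E/Z mixture) | CCOC(=O)C=C1CC[C@](C)(O)[C@@H](Br)C1 | intermediate
8 | ethyl 2-[(3S,4S)-3-bromo-4-chloro-4-methylcyclohexylidene]acetate (E/Z mixture) | CCOC(=O)C=C1CC[C@](C)(Cl)[C@@H](Br)C1 | intermediate
9 | ethyl 2-[(1R,3S,4S)-3-bromo-4-chloro-4-methylcyclohexyl]acetate | CCOC(=O)C[C@H]1CC[C@](C)(Cl)[C@@H](Br)C1 | intermediate
10 | 3-methylbut-2-en-1-ol (prenol) | CC(C)=CCO | starting material
11 | [(2S)-3,3-dimethyloxiran-2-yl]methanol | OC[C@@H]1OC1(C)C | intermediate
12 | [(2S)-3,3-dimethyloxiran-2-yl]methyl trifluoromethanesulfonate | O=S(=O)(OC[C@@H]1OC1(C)C)C(F)(F)F | intermediate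
13 | ethyl 2-[(1S,3S,4S)-3-bromo-4-chloro-4-methylcyclohexyl]-3-[(2S)-3,3-dimethyloxiran-2-yl]propanoate (epimers at C2) | CCOC(=O)C([C@H]1CC[C@](C)(Cl)[C@@H](Br)C1)C[C@@H]1OC1(C)C | intermediate
14 | ethyl (4R)-4-bromo-2-[(1S,3S,4S)-3-bromo-4-chloro-4-methylcyclohexyl]-5-hydroxy-5-methylhexanoate (epimers at C2) | CCOC(=O)C([C@H]1CC[C@](C)(Cl)[C@@H](Br)C1)C[C@@H](Br)C(C)(C)O | intermediate
15 | (5R)-5-bromo-3-[(1S,3S,4S)-3-bromo-4-chloro-4-methylcyclohexyl]-6,6-dimethyloxan-2-one (epimers at C3) | O=C1C([C@H]2CC[C@](C)(Cl)[C@@H](Br)C2)C[C@@H](Br)C(C)(C)O1 | intermediate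
16 | (3R)-3-bromo-5-[(1S,3S,4S)-3-bromo-4-chloro-4-methylcyclohexyl]-2,2-dimethyl-6-methylideneoxane (epimers at C5) | C=C1C([C@H]2CC[C@](C)(Cl)[C@@H](Br)C2)C[C@@H](Br)C(C)(C)O1 | intermediate
17 | (3R)-3-bromo-5-[(1S,3S,4S)-3-bromo-4-chloro-4-methylcyclohexyl]-2,2,6-trimethyl-3,4-dihydro-2H-pyran (laucapyranoid A) | CC1=C([C@H]2CC[C@](C)(Cl)[C@@H](Br)C2)C[C@@H](Br)C(C)(C)O1 | target

## Step count and risks

Total step count: 10. Longest linear sequence: 8 (steps 1–6, 9, 10).

The three steps most likely to fail:

Step 9. What may go wrong: proton transfer from the newly formed epoxy ester to unreacted enolate followed by intramolecular opening of the epoxide (cyclopropane formation), and capture of the Lewis-acid-activated epoxide by the ester carbonyl oxygen before bromide arrives. The fallback sets out from 9 and returns to the route at 13. The enolate of 9 (LiN(iPr)2, THF, −78 °C) is alkylated with prenyl bromide to ethyl 2-[(1S,3S,4S)-3-bromo-4-chloro-4-methylcyclohexyl]-5-methylhex-4-enoate F1, so that no epoxide is present during enolate chemistry. Shi epoxidation of the prenyl double bond with the enantiomeric ketone 1,2:4,5-di-O-isopropylidene-β-L-erythro-2,3-hexodiulo-2,6-pyranose (KHSO5, K2CO3, 0 °C) then gives 13 as an isolated compound. Bromide opening (Li2NiBr4, buffered work-up) and lactonization (TsOH) are then run as separate operations to reach 15.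

Step 5. What may go wrong: loss of a proton from the chlorosulfite or the bromonium ion (alkene formation), chloride capture of the bromonium ion at the secondary carbon (1,2-bromine shift), and erosion of enantiopurity by bromonium transfer. The fallback sets out from 5 and returns at 15. Alkene 5 is bromochlorinated directly with Bu4NBrCl2 (CH2Cl2, −78 °C; anti addition with chloride at the tertiary carbon), which gives 8 as a racemate, that is together with its enantiomer ethyl 2-[(3R,4R)-3-bromo-4-chloro-4-methylcyclohexylidene]acetate F2. Step 6 converts the pair into 9 and ethyl 2-[(1S,3R,4R)-3-bromo-4-chloro-4-methylcyclohexyl]acetate F3. Step 9 with enantiopure 12 then gives 15 and its diastereomer (5R)-5-bromo-3-[(1R,3R,4R)-3-bromo-4-chloro-4-methylcyclohexyl]-6,6-dimethyloxan-2-one F4, which should be separable by chromatography; the resolution through the enantiopure side-chain unit replaces the catalytic epoxidation.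

Step 6. What may go wrong: slow hydrogenation of the electron-poor trisubstituted alkene, during which the iridium hydride can move the double bond into the ring and so weaken facial control at ring carbon 1. The fallback sets out from 8 and returns at 9. The ester is reduced with (i-Bu)2AlH (CH2Cl2, −78 °C) to the allylic alcohol 2-[(3S,4S)-3-bromo-4-chloro-4-methylcyclohexylidene]ethan-1-ol F5. Its hydroxyl group binds [Ir(cod)(PCy3)(py)]PF6 and should make hydrogen delivery fast (H2, CH2Cl2, 0 °C), again anti to the axial bromine, to give 2-[(1R,3S,4S)-3-bromo-4-chloro-4-methylcyclohexyl]ethan-1-ol F6. Oxidation (TEMPO, PhI(OAc)2, then NaClO2) gives 2-[(1R,3S,4S)-3-bromo-4-chloro-4-methylcyclohexyl]acetic acid F7, and O-alkylation of the carboxylate (EtI, KHCO3, DMF) returns 9.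

## Further compounds

F1 | step 9 | ethyl 2-[(1S,3S,4S)-3-bromo-4-chloro-4-methylcyclohexyl]-5-methylhex-4-enoate | CCOC(=O)C(CC=C(C)C)[C@H]1CC[C@](C)(Cl)[C@@H](Br)C1
F2 | step 5 | ethyl 2-[(3R,4R)-3-bromo-4-chloro-4-methylcyclohexylidene]acetate | CCOC(=O)C=C1CC[C@@](C)(Cl)[C@H](Br)C1
F3 | step 5 | ethyl 2-[(1S,3R,4R)-3-bromo-4-chloro-4-methylcyclohexyl]acetate | CCOC(=O)C[C@@H]1CC[C@@](C)(Cl)[C@H](Br)C1
F4 | step 5 | (5R)-5-bromo-3-[(1R,3R,4R)-3-bromo-4-chloro-4-methylcyclohexyl]-6,6-dimethyloxan-2-one | O=C1C([C@@H]2CC[C@@](C)(Cl)[C@H](Br)C2)C[C@@H](Br)C(C)(C)O1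
F5 | step 6 | 2-[(3S,4S)-3-bromo-4-chloro-4-methylcyclohexylidene]ethan-1-ol | OCC=C1CC[C@](C)(Cl)[C@@H](Br)C1
F6 | step 6 | 2-[(1R,3S,4S)-3-bromo-4-chloro-4-methylcyclohexyl]ethan-1-ol | OCC[C@H]1CC[C@](C)(Cl)[C@@H](Br)C1
F7 | step 6 | 2-[(1R,3S,4S)-3-bromo-4-chloro-4-methylcyclohexyl]acetic acid | OC(=O)C[C@H]1CC[C@](C)(Cl)[C@@H](Br)C1
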